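**Assumptions:** The SMILES has 21 C atoms before the ring-closure digit, so the side chain is n-eicosyl (C20H41) on the ring carbon. The target has no stereocenters and is achiral, so no stereochemical control is needed.

## Retrosynthetic overview
- Target **1** (2-hydroxy-5-methoxy-3-eicosyl-1,4-benzoquinone) comes from regioselective mono-O-methylation of the 2,5-dihydroxyquinone **2** with TMS-diazomethane **3**.
- **2** comes from one-pot BBr3 per-demethylation and oxidative dearomatization (air) of 3-eicosyl-1,2,4,5-tetramethoxybenzene **4**. The oxidation is symmetry-neutral, so only one quinone constitution can form.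
- **4** comes from the key symmetry-breaking step: mono-lithiation of 1,2,4,5-tetramethoxybenzene **5** at the C–H flanked by two OMe groups, then alkylation with 1-bromoeicosane **6**.
- No ring is constructed. The benzene ring of **5** is carried through and converted to the quinone ring in the second step.

## Route

**Step 1**
Reactants: **5** 1,2,4,5-tetramethoxybenzene; **6** 1-bromoeicosane
Product: **4** 1-eicosyl-2,3,5,6-tetramethoxybenzene (3-eicosyl-1,2,4,5-tetramethoxybenzene)
Conditions: n-BuLi (1.05 equiv), TMEDA, THF, 0 °C, 2 h; then **6** (1.2 equiv), DMPU, –20 → 25 °C, 12 h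
Reagents that add atoms: 1-bromoeicosane (**6**), CCCCCCCCCCCCCCCCCCCCBr (adds C20H41)
Why: Directed ortho-lithiation removes one of the two equivalent C–H bonds, each flanked by two OMe groups. This desymmetrizes the arene, and SN2 alkylation of the aryllithium then installs the chain. No stereocenter is formed.

**Step 2**
Reactants: **4**
Product: **2** 2,5-dihydroxy-3-eicosyl-1,4-benzoquinone
Conditions: BBr3 (6 equiv), CH2Cl2, –78 → 25 °C, 16 h; then H2O, and stir open to air, 25 °C, 12 h
Reagents that add atoms: none (BBr3 and O2 leave no atoms in the product; all four ring oxygens come from the original OMe groups)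
Why: BBr3 cleaves all four aryl methyl ethers (Lewis-acid-assisted bromide SN2 on methyl) to give the electron-rich 3-eicosyl-1,2,4,5-tetrol. Air then removes 2 e⁻/2 H⁺, which dearomatizes the ring to the vinylogous-acid quinone. Oxidizing either para pair gives the same constitution, so there is no regiochemical problem and no stereocenter.

**Step 3**
Reactants: **2**; **3** trimethylsilyldiazomethane
Product: **1** Irisoquin-D (2-hydroxy-5-methoxy-3-eicosyl-1,4-benzoquinone)
Conditions: **3** (1.05 equiv, 2 M in hexanes), MeOH/toluene (1:4), 0 → 25 °C, 2 h
Reagents that add atoms: TMSCHN2 (**3**), C[Si](C)(C)C=[N+]=[N-] (adds CH3)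
Why: Proposed new method: acid-driven O-methylation with TMSCHN2/MeOH, which is the known methylation of acidic vinylogous acids such as hydroxyquinones. The 5-OH, remote from the alkyl group, should be the more acidic and less hindered of the two OH groups. It protonates the diazo carbon and the resulting anion is methylated, while the 2-OH (flanked by the eicosyl group) is left free. Closest known reaction type: diazoalkane O-methylation of embelin-type 2,5-dihydroxyquinones. No stereocenter is formed.

## Compound list
1 | Irisoquin-D, 2-hydroxy-5-methoxy-3-eicosyl-1,4-benzoquinone | CCCCCCCCCCCCCCCCCCCCC1=C(O)C(=O)C=C(OC)C1=O | target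
2 | 2,5-dihydroxy-3-eicosyl-1,4-benzoquinone | CCCCCCCCCCCCCCCCCCCCC1=C(O)C(=O)C=C(O)C1=O | intermediate
3 | trimethylsilyldiazomethane | C[Si](C)(C)C=[N+]=[N-] | starting material (reagent)
4 | 1-eicosyl-2,3,5,6-tetramethoxybenzene | CCCCCCCCCCCCCCCCCCCCc1c(OC)c(OC)cc(OC)c1OC | intermediate
5 | 1,2,4,5-tetramethoxybenzene | COc1cc(OC)c(OC)cc1OC | starting material
6 | 1-bromoeicosane | CCCCCCCCCCCCCCCCCCCCBr | starting material

## Summary
Total steps: 3. Longest linear sequence: 3 (5 → 4 → 2 → 1).

## Three steps most likely to fail
1. **Step 3 (regioselective mono-methylation).** The 2-OMe isomer and the 2,5-bis-OMe compound are both possible.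
   - Fallback: change the approach to 2-hydroxy-5-methoxy-1,4-benzoquinone, made by controlled hydrolysis of 2,5-dimethoxybenzoquinone. Alkylate it with heneicosanoic acid under Ag⁺/(NH4)2S2O8 decarboxylative radical conditions (Kochi–Anderson), then separate the C3/C6 regioisomers.
2. **Step 1 (hindered, chelated aryllithium plus a long-chain primary bromide).** Sluggish alkylation, dilithiation or proton transfer could lower the yield.
   - Fallback: Friedel–Crafts acylation of **5** with eicosanoyl chloride (SnCl4), then Et3SiH/TFA reduction of the aryl ketone to give **4**.
3. **Step 2 (one-pot per-demethylation and autoxidation).** The polyphenol may over-decompose or give an insoluble boron-containing mixture.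
   - Fallback: oxidize **4** first with CAN (MeCN/H2O) to 3-eicosyl-2,5-dimethoxybenzoquinone, then hydrolyze both vinylogous esters with KOH (aq. EtOH/THF, 60 °C) followed by HCl to give **2**.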